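Chain numbering: C1 is the ketone carbon, C2–C9 are the eight methylenes, and C9 is benzylic.

**Plan**
1. The retrosynthesis first cuts one O–CH3 bond, since the free 2-OH comes from a symmetric 2,6-dimethoxyphenyl ketone. It then restores a helper C9=O and an O-benzyl group, cuts C6–C7, and finally ties C6 back to C1.
2. The enabling feature is that C1 and the methylenes C2–C6 are the six atoms of a cyclohexane ring. Its carbinol carbon carries the electron-rich 2,6-dioxygenated benzene ring, which serves as a built-in site for one-electron oxidation.
3. The alkoxy radical of this 1-arylcyclohexanol opens to give the C1 ketone and a C6 radical. C7–C9 together with the 4-oxygenated benzene ring form an aryl vinyl ketone that accepts this radical at C7.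
4. Forward: ortho-lithiation of 1,3-dimethoxybenzene and addition to cyclohexanone builds the temporary ring, and α-methylenation of an acetophenone gives the acceptor. Ring opening with radical conjugate addition then joins the chain.
5. One hydrogenolysis removes the helper carbonyl and the benzyl group. BCl3 then differentiates the two methoxy groups.
6. Both benzene rings are bought, and no ring of the target has to be made. No stereochemistry has to be set.

Key step: step 3

Remark on the chemistry: the target has no stereocentre, stereogenic axis or configured double bond. It is achiral, so "single enantiomer" is taken to mean the compound as drawn.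

**Step 1**
Reactants: 1 1,3-dimethoxybenzene; 2 cyclohexanone
Product: 4 1-(2,6-dimethoxyphenyl)cyclohexan-1-ol, via 2,6-dimethoxyphenyllithium 3 (not isolated)
Conditions: n-BuLi, THF, 0 °C to rt; then 2, −78 °C to rt; then H2O (acid-free work-up, Et3N-deactivated silica)
Reagents that add atoms: none
Why: Directed ortho-metalation at the position flanked by both methoxy groups, followed by 1,2-addition of the aryllithium to the ketone, makes the aryl–C1 bond at the ring position that Friedel–Crafts acylation of resorcinol ethers does not reach.

**Step 2**
Reactants: 5 1-[4-(benzyloxy)phenyl]ethan-1-one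
Product: 7 1-[4-(benzyloxy)phenyl]prop-2-en-1-one, via diisopropylamino Mannich base 6 (not isolated)
Conditions: (CH2O)n, iPr2NH·TFA (1 equiv), TFA (10 mol %), THF, reflux; product stabilised with BHT and used at once
Reagents that add atoms: paraformaldehyde (as formaldehyde), C=O
Why: In this Mannich-type α-methylenation the enol of 5 attacks the iminium ion formed from formaldehyde and the secondary ammonium salt, and the hindered β-amino ketone 6 loses diisopropylamine by E1cB elimination to give the vinyl ketone.

**Step 3**
Reactants: 4 1-(2,6-dimethoxyphenyl)cyclohexan-1-ol; 7 1-[4-(benzyloxy)phenyl]prop-2-en-1-one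
Product: 9 9-[4-(benzyloxy)phenyl]-1-(2,6-dimethoxyphenyl)nonane-1,9-dione, via ring-opened primary radical 8 (not isolated)
Conditions: 7 (1.5 equiv, in portions), [Ir(dF(CF3)ppy)2(5,5'-d(CF3)bpy)]PF6 (2 mol %), 2,4,6-collidine (1 equiv), CH2Cl2, blue LEDs, rt, Ar
Reagents that add atoms: none
Why: The excited iridium photocatalyst takes one electron from the 2,6-dimethoxyphenyl ring of 4, collidine accepts the carbinol proton in a proton-coupled electron transfer, and the tertiary alkoxy radical so formed breaks the ring bond C1–C6 by β-scission, which creates the C1 aryl ketone and the primary C6 radical 8 in one event. Radical 8 adds to the unsubstituted vinyl terminus (C7) of 7, and the resulting α-acyl radical at C8 is reduced by the Ir(II) state and protonated by collidinium, so the step is redox-neutral and every atom of 4 and 7 ends up in 9. The closest known reaction types are the photocatalytic PCET ring opening of 1-arylcycloalkanols to distally functionalised aryl ketones and the Giese addition of alkyl radicals to vinyl ketones. No ring is closed (the temporary cyclohexane ring is opened) and no stereocentre is formed. Cross-selectivity is needed and is secured by polarity matching, since the nucleophilic primary radical meets only one electrophilic alkene, while the site of scission is unambiguous because the two ring bonds at C1 are equivalent by symmetry and loss of the aryl group would cost an aryl radical. Chemoselectivity of the oxidation rests on the acyl groups of 7 and 9, which make their arenes harder to oxidise than the alkyl-substituted dimethoxybenzene ring of 4, and relief of the crowding between the di-ortho-substituted ring and the quaternary carbinol carbon pulls the otherwise reversible opening of the six-membered ring forward.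

**Step 4**
Reactants: 9 9-[4-(benzyloxy)phenyl]-1-(2,6-dimethoxyphenyl)nonane-1,9-dione
Product: 12 1-(2,6-dimethoxyphenyl)-9-(4-hydroxyphenyl)nonan-1-one, via debenzylated diketone 10 (not isolated), via benzylic alcohol 11 (not isolated)
Conditions: H2 (4 bar), 10% Pd/C, AcOH, 50 °C
Reagents that add atoms: none
Why: Catalytic hydrogenolysis should cleave the benzyl ether and take the flat, unhindered 4-oxygenated aryl ketone at C9 through the benzylic alcohol to the methylene group (the classical Pd/C–acid reduction of para-oxygenated aryl ketones), whereas the C1 carbonyl, flanked by two ortho methoxy groups and twisted out of the ring plane, cannot lie on the catalyst surface and should remain.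

**Step 5**
Reactants: 12 1-(2,6-dimethoxyphenyl)-9-(4-hydroxyphenyl)nonan-1-one
Product: 14 1-(2-hydroxy-6-methoxyphenyl)-9-(4-hydroxyphenyl)nonan-1-one (target), via bis(dichloroboryl) chelate 13 (not isolated)
Conditions: BCl3 (3 equiv), CH2Cl2, −78 to 0 °C; then H2O
Reagents that add atoms: none
Why: In this chelation-directed ether cleavage BCl3 bound to the C1 carbonyl oxygen cleaves one of the two equivalent ortho O–CH3 bonds, and the six-membered boron chelate so formed occupies the carbonyl and shuts off cleavage of the second methoxy group, which gives the 2-hydroxy-6-methoxy pattern.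

**Compound list**
1 | 1,3-dimethoxybenzene | COc1cccc(OC)c1 | starting material
2 | cyclohexanone | O=C1CCCCC1 | starting material
3 | 2,6-dimethoxyphenyllithium | [Li]c1c(OC)cccc1OC | intermediate
4 | 1-(2,6-dimethoxyphenyl)cyclohexan-1-ol | COc1cccc(OC)c1C1(O)CCCCC1 | intermediate
5 | 1-[4-(benzyloxy)phenyl]ethan-1-one | CC(=O)c1ccc(OCc2ccccc2)cc1 | starting material
6 | 1-[4-(benzyloxy)phenyl]-3-(diisopropylamino)propan-1-one | CC(C)N(CCC(=O)c1ccc(OCc2ccccc2)cc1)C(C)C | intermediate
7 | 1-[4-(benzyloxy)phenyl]prop-2-en-1-one | C=CC(=O)c1ccc(OCc2ccccc2)cc1 | intermediate
8 | 6-(2,6-dimethoxyphenyl)-6-oxohexyl radical | COc1cccc(OC)c1C(=O)CCCC[CH2] | intermediate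
9 | 9-[4-(benzyloxy)phenyl]-1-(2,6-dimethoxyphenyl)nonane-1,9-dione | COc1cccc(OC)c1C(=O)CCCCCCCC(=O)c1ccc(OCc2ccccc2)cc1 | intermediate
10 | 1-(2,6-dimethoxyphenyl)-9-(4-hydroxyphenyl)nonane-1,9-dione | COc1cccc(OC)c1C(=O)CCCCCCCC(=O)c1ccc(O)cc1 | intermediate
11 | 1-(2,6-dimethoxyphenyl)-9-hydroxy-9-(4-hydroxyphenyl)nonan-1-one (racemic, transient) | COc1cccc(OC)c1C(=O)CCCCCCCC(O)c1ccc(O)cc1 | intermediate
12 | 1-(2,6-dimethoxyphenyl)-9-(4-hydroxyphenyl)nonan-1-one | COc1cccc(OC)c1C(=O)CCCCCCCCc1ccc(O)cc1 | intermediate
13 | bis(O-dichloroboryl) derivative of 14, with the ortho boron chelated to the C1 carbonyl | COc1cccc(OB(Cl)Cl)c1C(=O)CCCCCCCCc1ccc(OB(Cl)Cl)cc1 | intermediate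
14 | 1-(2-hydroxy-6-methoxyphenyl)-9-(4-hydroxyphenyl)nonan-1-one | COc1cccc(O)c1C(=O)CCCCCCCCc1ccc(O)cc1 | target

**Step count**
Total step count: 5.
Longest linear sequence: 4 steps (1, 3, 4, 5). The branch 2, 3, 4, 5 is equally long.

**Steps most likely to fail**

**Step 3.**
- The vinyl ketone may be lost to polymerisation or sensitised dimerisation. The radical may be lost to 1,5-hydrogen transfer from C2 or to re-closure before it is trapped.
- The fallback makes the same C6–C7 bond by a nickel-catalysed cross-electrophile coupling. It needs neither the temporary ring nor the helper carbonyl. It sets out from 3 and comes back to the route at 12.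
- Aryllithium 3 is added inversely to commercial 6-bromohexanoyl chloride (THF, −78 °C) to give 6-bromo-1-(2,6-dimethoxyphenyl)hexan-1-one F1. The di-ortho-substituted ketone is too hindered for a second addition.
- Commercial 4-(benzyloxy)benzaldehyde is treated with vinylmagnesium bromide, and the alkoxide is quenched with acetic anhydride. This gives racemic 1-[4-(benzyloxy)phenyl]allyl acetate F2.
- NiCl2·glyme, 4,4',4''-tri-tert-butylterpyridine and zinc dust in DMA/THF join the two electrophiles. The bromide enters as an alkyl radical. The acetate enters as a π-allylnickel species that reacts at its unsubstituted terminus. The product is (E)-9-[4-(benzyloxy)phenyl]-1-(2,6-dimethoxyphenyl)non-8-en-1-one F3.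
- Neutral hydrogenation (H2, 1 atm, Pd/C, EtOH, rt) saturates the styrene double bond and cleaves the benzyl ether to give 12.

**Step 4.**
- The hydrogenolysis may stall at the stage of the deactivated phenolic ketone. Forcing it may start to erode the hindered C1 carbonyl.
- The fallback moves the discrimination between the two carbonyl groups from the catalyst surface to a hydride reagent. It sets out from 9 and comes back at 12.
- NaBH4 (MeOH/THF, −20 °C) or LiAlH(OtBu)3 should reduce only the unhindered C9 carbonyl. This gives racemic 9-[4-(benzyloxy)phenyl]-1-(2,6-dimethoxyphenyl)-9-hydroxynonan-1-one F4.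
- The 4-oxygenated benzylic C–OH bond and the benzyl ether of F4 are then cleaved under neutral, mild conditions (H2, 1 atm, Pd/C, EtOH, rt). Aryl ketones are not touched under these conditions, and the product is 12.

**Step 1.**
- The hindered aryllithium may act as a base and enolise cyclohexanone. The electron-rich tertiary benzylic alcohol may also lose water during work-up.
- The fallback builds the six-membered ring onto an aryl carbonyl carbon instead of buying it, so no enolisable partner is present. It sets out from 3 and comes back at 4.
- Aryllithium 3 is quenched with methyl chloroformate to give methyl 2,6-dimethoxybenzoate F5.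
- 1,5-Dibromopentane and magnesium in THF give pentane-1,5-diylbis(magnesium bromide) F6.
- Double addition of F6 to F5 (THF, reflux) gives 4 after neutral work-up. The second addition is an intramolecular closure of the six-membered ring.

**Further compounds**
F1 | step 3 | 6-bromo-1-(2,6-dimethoxyphenyl)hexan-1-one | COc1cccc(OC)c1C(=O)CCCCCBr
F2 | step 3 | 1-[4-(benzyloxy)phenyl]allyl acetate (racemic) | C=CC(OC(C)=O)c1ccc(OCc2ccccc2)cc1
F3 | step 3 | (E)-9-[4-(benzyloxy)phenyl]-1-(2,6-dimethoxyphenyl)non-8-en-1-one | COc1cccc(OC)c1C(=O)CCCCCC/C=C/c1ccc(OCc2ccccc2)cc1
F4 | step 4 | 9-[4-(benzyloxy)phenyl]-1-(2,6-dimethoxyphenyl)-9-hydroxynonan-1-one (racemic) | COc1cccc(OC)c1C(=O)CCCCCCCC(O)c1ccc(OCc2ccccc2)cc1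
F5 | step 1 | methyl 2,6-dimethoxybenzoate | COC(=O)c1c(OC)cccc1OC
F6 | step 1 | pentane-1,5-diylbis(magnesium bromide) | Br[Mg]CCCCC[Mg]Br
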